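**Plan**

- Ring positions are numbered as in 2-methoxy-6-alkyl-1,4-benzoquinone: C1 and C4 are the carbonyls, C2 carries OMe, C3 and C5 are C–H, C6 carries the side chain. The C2 and C4 oxygens flank C3–H, so the ring is an oxidised 5-alkylresorcinol, i.e. a masked 1,3-dicarbonyl: C2–C3 is a Claisen bond (ester carbon to α-carbon) and C6 sits β to that ester carbon.
- Retrosynthesis: remove the C1 oxygen (para-oxidation of a 3-methoxy-5-alkylphenol), the O-methyl and O-acetyl groups, and re-attach two temporary CO2tBu groups at C3 and C5. Then cut C2–C3 (Dieckmann) and C5–C6 (Michael) to give a 2-ynoate and di-tert-butyl acetonedicarboxylate. Cut the ynoate at its propargylic C–C bond to methyl propiolate and (R)-2-tridecyloxirane, and the oxirane to (R)-epichlorohydrin and a C12 Grignard reagent.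
- Forward: the chain is joined first (C12 + C3, then + C3 propiolate). The only ring is then built in one annulation that delivers the resorcinol with all substituents placed. The finish is mono-O-methylation, silyl-to-acetyl exchange, removal of the two carboxyl helpers and para-oxidation to the quinone.
- Stereochemistry: the single (R) centre comes from (R)-epichlorohydrin. Both C–C bond formations occur at the neighbouring CH2 carbons and its C–O bond is never broken.

Key step: step 5

Remark: compounds 1, 2, 5 and 9 are taken as commercial; the side-chain stereocentre of the target is read as (R).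

**Step 1**
Reactants: 1 (R)-epichlorohydrin; 2 dodecylmagnesium bromide
Product: 3 (2R)-1-chloropentadecan-2-ol
Conditions: CuI (10 mol %), THF, −40 to −20 °C; aq. NH4Cl
Reagents that add atoms: none
Why: Copper-catalysed Grignard opening of the epoxide at its unsubstituted carbon (SN2) leaves the stereocentre untouched, so the configuration of 1 is carried into the chlorohydrin.

**Step 2**
Reactants: 3 (2R)-1-chloropentadecan-2-ol
Product: 4 (2R)-2-tridecyloxirane
Conditions: powdered NaOH, Et2O, rt
Reagents that add atoms: none
Why: Intramolecular Williamson etherification closes the epoxide by displacement of the primary chloride, again without touching the C–O bond of the stereocentre.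

**Step 3**
Reactants: 4 (2R)-2-tridecyloxirane; 5 methyl propiolate
Product: 7 methyl (5R)-5-hydroxyoctadec-2-ynoate, via lithium acetylide 6 (not isolated)
Conditions: 5, n-BuLi, THF, −78 °C; BF3·OEt2; then 4, −78 °C; aq. NH4Cl
Reagents that add atoms: none
Why: BF3-promoted opening of a terminal epoxide by a lithium acetylide (Yamaguchi alkynylation) occurs at the CH2 carbon, so the carbinol centre keeps its configuration.

**Step 4**
Reactants: 7 methyl (5R)-5-hydroxyoctadec-2-ynoate
Product: 8 methyl (5R)-5-(tert-butyldimethylsilyloxy)octadec-2-ynoate
Conditions: TBSOTf, 2,6-lutidine, CH2Cl2, −78 to 0 °C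
Reagents that add atoms: tert-butyldimethylsilyl triflate, CC(C)(C)[Si](C)(C)OS(=O)(=O)C(F)(F)F
Why: Silylation of the secondary alcohol with a silyl triflate and a hindered, non-nucleophilic base masks the oxygen as a poor leaving group for the basic annulation and leaves the ynoate untouched.

**Step 5**
Reactants: 8 methyl (5R)-5-(tert-butyldimethylsilyloxy)octadec-2-ynoate; 9 di-tert-butyl 3-oxopentanedioate
Product: 11 di-tert-butyl 6-[(2R)-2-(tert-butyldimethylsilyloxy)pentadecyl]-2,4-dihydroxybenzene-1,3-dicarboxylate, via Michael adduct 10 (not isolated)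
Conditions: 9, NaH, THF, 0 °C; then 8, rt to 65 °C; aq. HCl (1 M), 0 °C
Reagents that add atoms: none
Why: The sodium enolate of 9 should add through one α-carbon to the β-carbon of ynoate 8 to give triester 10, whose delocalised anion equilibrates to the Z geometry; the enolate at the other α-carbon then attacks the methyl ester carbonyl, methoxide leaves and the cyclohexadienone enolises irreversibly to the resorcinol. The closest known reaction type is the Michael addition–Dieckmann benzannulation of acetonedicarboxylates with 2-alkynoates, the classical entry to 5-alkylresorcinols. The six-membered ring closes in a 6-(enolexo)-exo-trig acyl substitution, and the bond formed joins the future C3–H carbon to the future methoxy-bearing C2. No new stereocentre arises and the existing one lies outside the reacting array. The step needs C-acylation rather than O-acylation (which would give a 2-pyranone) and attack on the ynoate-derived ester only: the second ester of 9 acidifies the attacking CH2 and aromatisation is the thermodynamic sink, while the tert-butyl esters resist acyl substitution and alkoxide exchange. The silyloxy group is a poor leaving group, which should suppress vinylogous elimination under the weakly basic enolate conditions.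

**Step 6**
Reactants: 11 di-tert-butyl 6-[(2R)-2-(tert-butyldimethylsilyloxy)pentadecyl]-2,4-dihydroxybenzene-1,3-dicarboxylate
Product: 12 di-tert-butyl 6-[(2R)-2-(tert-butyldimethylsilyloxy)pentadecyl]-2-hydroxy-4-methoxybenzene-1,3-dicarboxylate
Conditions: MeI (1.1 equiv), K2CO3, acetone, rt to 40 °C
Reagents that add atoms: iodomethane, CI
Why: Williamson O-methylation should take the 4-hydroxyl, which has one open flank, while the 2-hydroxyl buried between two tert-butyl esters and chelated to them resists a second alkylation; methylation at either oxygen would in any case lead to the same phenol 16 once both carboxyl groups are gone.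

**Step 7**
Reactants: 12 di-tert-butyl 6-[(2R)-2-(tert-butyldimethylsilyloxy)pentadecyl]-2-hydroxy-4-methoxybenzene-1,3-dicarboxylate
Product: 13 di-tert-butyl 2-hydroxy-6-[(2R)-2-hydroxypentadecyl]-4-methoxybenzene-1,3-dicarboxylate
Conditions: HF·pyridine, pyridine/THF, 0 °C to rt
Reagents that add atoms: none
Why: Fluoride-mediated desilylation under buffered, non-alkoxide conditions frees the secondary alcohol, and the neighbouring tert-butyl ester is too hindered to lactonise with a neutral alcohol.

**Step 8**
Reactants: 13 di-tert-butyl 2-hydroxy-6-[(2R)-2-hydroxypentadecyl]-4-methoxybenzene-1,3-dicarboxylate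
Product: 14 di-tert-butyl 6-[(2R)-2-acetoxypentadecyl]-2-hydroxy-4-methoxybenzene-1,3-dicarboxylate
Conditions: Ac2O, pyridine, CH2Cl2, rt
Reagents that add atoms: acetic anhydride, CC(=O)OC(C)=O
Why: Pyridine-mediated acetylation of the secondary alcohol proceeds with retention (the C–O bond is not broken), while the remaining phenol, flanked by two tert-butyl esters and hydrogen-bonded to them, should stay unacylated.

**Step 9**
Reactants: 14 di-tert-butyl 6-[(2R)-2-acetoxypentadecyl]-2-hydroxy-4-methoxybenzene-1,3-dicarboxylate
Product: 16 (2R)-1-(3-hydroxy-5-methoxyphenyl)pentadecan-2-yl acetate, via diacid 15 (not isolated)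
Conditions: TFA/CH2Cl2, rt; evaporate; then DMF, 120–140 °C
Reagents that add atoms: none
Why: Acidolysis of the tert-butyl esters (loss of 2-methylpropene) followed by thermal protodecarboxylation of the two salicylic-type acids, each ortho or para to both oxygen donors, should strip the helper groups; the ring is electron-poor and almost fully substituted while tert-butyl cations are present, and the acetate tolerates anhydrous acid.

**Step 10**
Reactants: 16 (2R)-1-(3-hydroxy-5-methoxyphenyl)pentadecan-2-yl acetate
Product: 17 (2R)-1-(5-methoxy-3,6-dioxocyclohexa-1,4-dien-1-yl)pentadecan-2-yl acetate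
Conditions: K2[ON(SO3)2] (Fremy's salt, 2.5 equiv), KH2PO4, acetone/H2O, rt
Reagents that add atoms: Fremy's salt (dipotassium nitrosodisulfonate), [K+].[K+].[O]N(S(=O)(=O)[O-])S(=O)(=O)[O-]
Why: Teuber oxidation: the phenoxyl radical is trapped by a second nitroxide at the free para position (the carbon between OMe and the side chain) and loss of imidodisulfonate gives the para-quinone, as known for 3-methoxy-5-alkylphenols; the acetate is inert to the buffered medium.

**Compound list**

1 | (R)-epichlorohydrin, (2R)-2-(chloromethyl)oxirane | ClC[C@H]1CO1 | starting material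
2 | dodecylmagnesium bromide | CCCCCCCCCCCC[Mg]Br | starting material
3 | (2R)-1-chloropentadecan-2-ol | CCCCCCCCCCCCC[C@@H](O)CCl | intermediate
4 | (2R)-2-tridecyloxirane | CCCCCCCCCCCCC[C@@H]1CO1 | intermediate
5 | methyl propiolate | C#CC(=O)OC | starting material
6 | lithium acetylide of methyl propiolate (methyl 3-lithiopropiolate), not isolated | [Li]C#CC(=O)OC | intermediate
7 | methyl (5R)-5-hydroxyoctadec-2-ynoate | CCCCCCCCCCCCC[C@@H](O)CC#CC(=O)OC | intermediate
8 | methyl (5R)-5-(tert-butyldimethylsilyloxy)octadec-2-ynoate | CCCCCCCCCCCCC[C@@H](O[Si](C)(C)C(C)(C)C)CC#CC(=O)OC | intermediate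
9 | di-tert-butyl 3-oxopentanedioate (di-tert-butyl acetonedicarboxylate) | CC(C)(C)OC(=O)CC(=O)CC(=O)OC(C)(C)C | starting material
10 | Michael adduct, di-tert-butyl 2-[(2Z,5R)-5-(tert-butyldimethylsilyloxy)-1-methoxy-1-oxooctadec-2-en-3-yl]-3-oxopentanedioate, not isolated | CCCCCCCCCCCCC[C@@H](O[Si](C)(C)C(C)(C)C)C/C(=C/C(=O)OC)C(C(=O)OC(C)(C)C)C(=O)CC(=O)OC(C)(C)C | intermediate
11 | di-tert-butyl 6-[(2R)-2-(tert-butyldimethylsilyloxy)pentadecyl]-2,4-dihydroxybenzene-1,3-dicarboxylate | CCCCCCCCCCCCC[C@@H](O[Si](C)(C)C(C)(C)C)Cc1cc(O)c(C(=O)OC(C)(C)C)c(O)c1C(=O)OC(C)(C)C | intermediate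
12 | di-tert-butyl 6-[(2R)-2-(tert-butyldimethylsilyloxy)pentadecyl]-2-hydroxy-4-methoxybenzene-1,3-dicarboxylate | CCCCCCCCCCCCC[C@@H](O[Si](C)(C)C(C)(C)C)Cc1cc(OC)c(C(=O)OC(C)(C)C)c(O)c1C(=O)OC(C)(C)C | intermediate
13 | di-tert-butyl 2-hydroxy-6-[(2R)-2-hydroxypentadecyl]-4-methoxybenzene-1,3-dicarboxylate | CCCCCCCCCCCCC[C@@H](O)Cc1cc(OC)c(C(=O)OC(C)(C)C)c(O)c1C(=O)OC(C)(C)C | intermediate
14 | di-tert-butyl 6-[(2R)-2-acetoxypentadecyl]-2-hydroxy-4-methoxybenzene-1,3-dicarboxylate | CCCCCCCCCCCCC[C@@H](OC(C)=O)Cc1cc(OC)c(C(=O)OC(C)(C)C)c(O)c1C(=O)OC(C)(C)C | intermediate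
15 | diacid, 6-[(2R)-2-acetoxypentadecyl]-2-hydroxy-4-methoxybenzene-1,3-dicarboxylic acid, not isolated | CCCCCCCCCCCCC[C@@H](OC(C)=O)Cc1cc(OC)c(C(O)=O)c(O)c1C(O)=O | intermediate
16 | (2R)-1-(3-hydroxy-5-methoxyphenyl)pentadecan-2-yl acetate | CCCCCCCCCCCCC[C@@H](OC(C)=O)Cc1cc(O)cc(OC)c1 | intermediate
17 | (2R)-1-(5-methoxy-3,6-dioxocyclohexa-1,4-dien-1-yl)pentadecan-2-yl acetate | CCCCCCCCCCCCC[C@H](CC1=CC(=O)C=C(OC)C1=O)OC(C)=O | target

**Step count and risks**

Total step count: 10. Longest linear sequence: 10 steps (from 1 and 2; compounds 5 and 9 enter as commercial reagents).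

Steps most likely to fail:

1. Step 5 (annulation). After the conjugate addition the enolate may acylate through oxygen, closing irreversibly to a 2-pyranone. The ynoate may also isomerise to the allenoate and expel the silyloxy group by vinylogous elimination while the bulky donor adds slowly. The fallback lowers the oxidation level of the acceptor, so that O-acylation becomes reversible and no allene can form. Setting out from 8, Lindlar semihydrogenation (H2, Pd on CaCO3 poisoned with Pb(OAc)2, quinoline, EtOAc) should give methyl (2Z,5R)-5-(tert-butyldimethylsilyloxy)octadec-2-enoate F1. Michael addition–Dieckmann cyclisation of F1 with 9 (NaOtBu, tBuOH/THF, reflux) should give the dihydroresorcinol di-tert-butyl 4-[(2R)-2-(tert-butyldimethylsilyloxy)pentadecyl]-2,6-dioxocyclohexane-1,3-dicarboxylate F2. Dehydrogenation with DDQ (dioxane, 80 °C) would then aromatise it, and the route is rejoined at 11.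

2. Step 9 (removal of the two carboxyl helpers). The second loss of carbon dioxide may stall, because ipso-protonation of a ring that still carries one carboxyl group is slow, and prolonged heating could begin to cost the acetate. The fallback replaces arenium-ion decarboxylation by metal-mediated protodecarboxylation. Setting out from 14, the tert-butyl groups are removed with TFA as before to give the diacid 15. Catalytic Ag2CO3 with AcOH in DMSO at 120 °C should then convert the ortho-substituted carboxylates by decarboxylative argentation and protodemetalation, rejoining the route at 16. This fallback passes only through numbered compounds and makes no further compound (entry F0).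

3. Step 7 (desilylation). The liberated alcohol may lactonise onto the neighbouring ester to a 3,4-dihydroisocoumarin, or the tert-butyl esters may be partly cleaved by the acidic fluoride source. The fallback avoids a free hydroxy diester altogether by carrying the acetate through the annulation. Setting out from 7, acetylation (Ac2O, pyridine, catalytic DMAP, CH2Cl2, 0 °C) should give methyl (5R)-5-acetoxyoctadec-2-ynoate F3. Annulation of F3 with 9 under the conditions of step 5, held at the lowest workable temperature, should give di-tert-butyl 6-[(2R)-2-acetoxypentadecyl]-2,4-dihydroxybenzene-1,3-dicarboxylate F4. Methylation as in step 6 (MeI, K2CO3, acetone) rejoins the route at 14. This variant is held in reserve because acetate is a better leaving group than silyloxide in the basic annulation.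

**Further compounds**

F1 | step 5 | methyl (2Z,5R)-5-(tert-butyldimethylsilyloxy)octadec-2-enoate | CCCCCCCCCCCCC[C@@H](O[Si](C)(C)C(C)(C)C)C/C=C\C(=O)OC
F2 | step 5 | di-tert-butyl 4-[(2R)-2-(tert-butyldimethylsilyloxy)pentadecyl]-2,6-dioxocyclohexane-1,3-dicarboxylate | CCCCCCCCCCCCC[C@@H](O[Si](C)(C)C(C)(C)C)CC1CC(=O)C(C(=O)OC(C)(C)C)C(=O)C1C(=O)OC(C)(C)C
F0 | step 9 | none | none
F3 | step 7 | methyl (5R)-5-acetoxyoctadec-2-ynoate | CCCCCCCCCCCCC[C@@H](OC(C)=O)CC#CC(=O)OC
F4 | step 7 | di-tert-butyl 6-[(2R)-2-acetoxypentadecyl]-2,4-dihydroxybenzene-1,3-dicarboxylate | CCCCCCCCCCCCC[C@@H](OC(C)=O)Cc1cc(O)c(C(=O)OC(C)(C)C)c(O)c1C(=O)OC(C)(C)C
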